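**Retrosynthetic overview**
- The target comes from its 7,4'-di-O-allyl ether by Pd-catalysed deallylation; nothing else is protected.
- Key disconnection: the C3–C4 bond. The aldehyde carbon of a fully prenylated aryl keto-aldehyde, turned into an acyl-anion equivalent (Breslow intermediate) by a chiral triazolylidene, attacks the aryl ketone carbonyl. This intramolecular crossed benzoin closes the pyranone ring (the only ring formed; both benzene rings are bought) and sets C3.
- The keto-aldehyde comes from Williamson union of a 3-prenyl-phloroglucinaldehyde 4-O-allyl ether with a phenacyl bromide.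
- The aldehyde half comes from 2,4,6-trihydroxybenzaldehyde (C-prenylation, 4-O-allylation); the bromide half from 2,4-dihydroxyacetophenone (C-prenylation, O-allylation/O-methylation, α-bromination).

Shorthand: prenyl = 3-methylbut-2-en-1-yl; allyl = prop-2-en-1-yl.

Assumption: the target is the (3R)-enantiomer (CIP from the given SMILES). The sense of induction in step 7 must be confirmed by ECD on the first batch; both catalyst antipodes are equally available.

**Route**

Step 1
Reactants: 1 2,4,6-trihydroxybenzaldehyde; 2 prenyl bromide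
Product: 3 2,4,6-trihydroxy-3-prenylbenzaldehyde
Conditions: DBU (1.1 eq), THF, 0 °C → rt (1 in 1.5-fold excess)
Reagents that add atoms: none
Why: C-alkylation of the acylphloroglucinol phenoxide (phenoxide C-prenylation); the two free ring carbons of 1 are equivalent, so mono-prenylation gives one constitutional isomer (O- and di-prenyl by-products are separated, modest yield expected).

Step 2
Reactants: 3 2,4,6-trihydroxy-3-prenylbenzaldehyde
Product: 4 4-(allyloxy)-2,6-dihydroxy-3-prenylbenzaldehyde
Conditions: allyl bromide (1.05 eq), K2CO3 (1.0 eq), acetone, 0 °C → rt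
Reagents that add atoms: allyl bromide, C=CCBr
Why: Williamson etherification selective for the 4-OH, which is para to the formyl group, the most acidic and the only phenol not chelated to C=O.

Step 3
Reactants: 5 2,4-dihydroxyacetophenone; 2 prenyl bromide
Product: 6 1-(2,4-dihydroxy-3-prenylphenyl)ethan-1-one
Conditions: 10% aq KOH, 0 °C → rt
Reagents that add atoms: none
Why: C-prenylation of the resacetophenone dianion in water, which favours attack at C3 between the two oxygens (known reaction type, modest yield; 5-prenyl and O-prenyl isomers removed by chromatography).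

Step 4
Reactants: 6 1-(2,4-dihydroxy-3-prenylphenyl)ethan-1-one
Product: 8 1-[4-(allyloxy)-2-methoxy-3-prenylphenyl]ethan-1-one, via 4-O-allyl ether 7 (not isolated)
Conditions: allyl bromide (1.05 eq), K2CO3, DMF, rt; then MeI (3 eq), K2CO3, 50 °C (one pot)
Reagents that add atoms: allyl bromide, C=CCBr; iodomethane, CI
Why: Two sequential Williamson etherifications sorted by acidity: the free 4-OH reacts at rt, while the chelated, doubly flanked 2-OH reacts only with the small electrophile MeI on warming.

Step 5
Reactants: 8 1-[4-(allyloxy)-2-methoxy-3-prenylphenyl]ethan-1-one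
Product: 10 1-[4-(allyloxy)-2-methoxy-3-prenylphenyl]-2-bromoethan-1-one, via TMS enol ether 9 (not isolated)
Conditions: TMSOTf, Et3N, CH2Cl2, 0 °C; then NBS (1.0 eq), THF, −78 → 0 °C
Reagents that add atoms: N-bromosuccinimide, BrN1C(=O)CCC1=O; trimethylsilyl triflate, C[Si](C)(C)OS(=O)(=O)C(F)(F)F (silicon only in intermediate 9)
Why: Soft enolisation to the silyl enol ether followed by electrophilic α-bromination; at −78 °C the enol ether should outcompete the prenyl and allyl alkenes and the arene for NBS.

Step 6
Reactants: 4 4-(allyloxy)-2,6-dihydroxy-3-prenylbenzaldehyde; 10 1-[4-(allyloxy)-2-methoxy-3-prenylphenyl]-2-bromoethan-1-one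
Product: 11 4-(allyloxy)-2-hydroxy-6-{2-[4-(allyloxy)-2-methoxy-3-prenylphenyl]-2-oxoethoxy}-3-prenylbenzaldehyde
Conditions: K2CO3 (1.1 eq), acetone, 0 °C → rt (4 in slight excess, no heating)
Reagents that add atoms: none
Why: Williamson etherification (SN2 on the phenacyl bromide) at the 6-OH, which is flanked only by H, in preference to the 2-OH, which is buttressed by the prenyl group and more tightly chelated to the aldehyde; the remaining chelated OH resists a second alkylation, and room temperature avoids Rap–Stoermer aldol closure to a benzofuran.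

Step 7
Reactants: 11 4-(allyloxy)-2-hydroxy-6-{2-[4-(allyloxy)-2-methoxy-3-prenylphenyl]-2-oxoethoxy}-3-prenylbenzaldehyde
Product: 13 (3R)-7-(allyloxy)-3-[4-(allyloxy)-2-methoxy-3-prenylphenyl]-3,5-dihydroxy-6-prenyl-2,3-dihydro-4H-chromen-4-one, via Breslow enaminol 12 (not isolated)
Conditions: cis-2-(pentafluorophenyl)-5a,10b-dihydro-4H,6H-indeno[2,1-b][1,2,4]triazolo[4,3-d][1,4]oxazin-2-ium tetrafluoroborate (15 mol%, of the handedness that delivers 3R), i-Pr2NEt (15 mol%), toluene, 4 Å MS, Ar, rt → 40 °C
Reagents that add atoms: none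
Why: NHC-catalysed intramolecular crossed aldehyde–ketone benzoin cyclisation: the carbene turns the aldehyde into a Breslow enaminol (acyl-anion equivalent) whose carbon adds 6-exo to the aryl ketone carbonyl and the catalyst is released from the α-ketol; the indane wall of the catalyst leaves one enaminol face open and the ketone, its oxygen hydrogen-bonded to the enol OH, is taken on its Si face, which sets (3R), while the weak amine base in toluene keeps the chelated 2-OH protonated and holds back the competing aldol.

Step 8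
Reactants: 13 (3R)-7-(allyloxy)-3-[4-(allyloxy)-2-methoxy-3-prenylphenyl]-3,5-dihydroxy-6-prenyl-2,3-dihydro-4H-chromen-4-one
Product: 14 (3R)-3,5,7-trihydroxy-3-[4-hydroxy-2-methoxy-3-prenylphenyl]-6-prenyl-2,3-dihydro-4H-chromen-4-one
Conditions: Pd(PPh3)4 (5 mol%), morpholine (10 eq), THF, rt, degassed
Reagents that add atoms: none
Why: Pd(0)-catalysed allyl transfer from the two aryl allyl ethers to morpholine (Tsuji–Trost deallylation) under neutral conditions that leave the C-prenyl groups, the acid- and base-sensitive tertiary α-ketol and the C3 stereocentre untouched.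

**Compound list**

1 | 2,4,6-trihydroxybenzaldehyde | O=Cc1c(O)cc(O)cc1O | starting material
2 | prenyl bromide (1-bromo-3-methylbut-2-ene) | CC(C)=CCBr | starting material
3 | 2,4,6-trihydroxy-3-(3-methylbut-2-en-1-yl)benzaldehyde | O=Cc1c(O)cc(O)c(CC=C(C)C)c1O | intermediate
4 | 2,6-dihydroxy-3-(3-methylbut-2-en-1-yl)-4-(prop-2-en-1-yloxy)benzaldehyde | O=Cc1c(O)cc(OCC=C)c(CC=C(C)C)c1O | intermediate
5 | 1-(2,4-dihydroxyphenyl)ethan-1-one | CC(=O)c1ccc(O)cc1O | starting material
6 | 1-[2,4-dihydroxy-3-(3-methylbut-2-en-1-yl)phenyl]ethan-1-one | CC(=O)c1ccc(O)c(CC=C(C)C)c1O | intermediate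
7 | 1-[2-hydroxy-3-(3-methylbut-2-en-1-yl)-4-(prop-2-en-1-yloxy)phenyl]ethan-1-one | CC(=O)c1ccc(OCC=C)c(CC=C(C)C)c1O | intermediate (not isolated)
8 | 1-[2-methoxy-3-(3-methylbut-2-en-1-yl)-4-(prop-2-en-1-yloxy)phenyl]ethan-1-one | CC(=O)c1ccc(OCC=C)c(CC=C(C)C)c1OC | intermediate
9 | trimethyl({1-[2-methoxy-3-(3-methylbut-2-en-1-yl)-4-(prop-2-en-1-yloxy)phenyl]ethenyl}oxy)silane | C=C(O[Si](C)(C)C)c1ccc(OCC=C)c(CC=C(C)C)c1OC | intermediate (not isolated)
10 | 2-bromo-1-[2-methoxy-3-(3-methylbut-2-en-1-yl)-4-(prop-2-en-1-yloxy)phenyl]ethan-1-one | BrCC(=O)c1ccc(OCC=C)c(CC=C(C)C)c1OC | intermediate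
11 | 2-hydroxy-6-{2-[2-methoxy-3-(3-methylbut-2-en-1-yl)-4-(prop-2-en-1-yloxy)phenyl]-2-oxoethoxy}-3-(3-methylbut-2-en-1-yl)-4-(prop-2-en-1-yloxy)benzaldehyde | O=Cc1c(O)c(CC=C(C)C)c(OCC=C)cc1OCC(=O)c1ccc(OCC=C)c(CC=C(C)C)c1OC | intermediate
12 | Breslow enaminol of 11 with the cis-fused N-pentafluorophenyl triazolylidene (carbene carbon joined by C=C to the former aldehyde carbon, which carries OH; the SMILES omits the configuration of the catalyst) | OC(=C1N(c2c(F)c(F)c(F)c(F)c2F)N=C2COC3Cc4ccccc4C3N12)c1c(O)c(CC=C(C)C)c(OCC=C)cc1OCC(=O)c1ccc(OCC=C)c(CC=C(C)C)c1OC | intermediate (not isolated)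
13 | (3R)-3,5-dihydroxy-3-[2-methoxy-3-(3-methylbut-2-en-1-yl)-4-(prop-2-en-1-yloxy)phenyl]-6-(3-methylbut-2-en-1-yl)-7-(prop-2-en-1-yloxy)-2,3-dihydro-4H-chromen-4-one | COc1c([C@@]2(O)COc3cc(OCC=C)c(CC=C(C)C)c(O)c3C2=O)ccc(OCC=C)c1CC=C(C)C | intermediate
14 | (3R)-3,5,7-trihydroxy-3-[4-hydroxy-2-methoxy-3-(3-methylbut-2-en-1-yl)phenyl]-6-(3-methylbut-2-en-1-yl)-2,3-dihydro-4H-chromen-4-one | COc1c([C@@]2(O)COc3cc(O)c(CC=C(C)C)c(O)c3C2=O)ccc(O)c1CC=C(C)C | target

**Totals**
Total step count: 8. Longest linear sequence: 6 (steps 3, 4, 5, 6, 7, 8, from 5 to 14).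

**Steps most likely to fail, with fallbacks**

Step 7. The aldehyde is 2,6-dioxygenated, electron-rich and carries a free chelated ortho-OH; the acceptor is an electron-rich o-methoxyaryl ketone; the substrate is enolisable, so aldol closure to a benzofuran competes; and the ee rests on an untested substrate class. The fallback sets out from 11 and removes the acidic chelated phenol before the cyclisation. Base-free Mitsunobu O-allylation of the 2-OH (allyl alcohol, PPh3, DIAD, THF, 0 °C → rt) gives the tri-O-allyl keto-aldehyde F1, a fully capped 2,6-dialkoxybenzaldehyde. The same triazolium-catalysed benzoin cyclisation (catalyst enantiomer again chosen for the C3 configuration) then gives the (3R)-5,7,4'-tri-O-allyl chromanone F2. Pd(PPh3)4/morpholine removes all three allyl groups at once, and the fallback comes back to the route at 14.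

Step 6. Risks are alkylation at the wrong ortho-OH, double alkylation, and base-induced Rap–Stoermer aldol of the product. The fallback sets out from 10 and makes the ether bond without any base by activating the alcohol partner instead of the halide. Sodium formate in aqueous ethanol at reflux converts 10 into the α-hydroxy ketone F3. Mitsunobu coupling of F3 with phenol 4 (PPh3, DIAD, toluene, 0 °C) should engage only the accessible, more acidic 6-OH, and no enolate or phenoxide is ever present. It comes back to the route at 11.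

Step 1. C-prenylation of the trihydroxybenzaldehyde can be low-yielding through O- and poly-prenylation. The fallback sets out from 2 and commercial phloroglucinol (Oc1cc(O)cc(O)c1) and reverses the order of the two substitutions. Prenylation of excess phloroglucinol with 2 (aq KOH, 0 °C) gives 2-prenylphloroglucinol F4. Magnesium-mediated ortho-formylation (MgCl2, Et3N, paraformaldehyde, MeCN, reflux) at either of its two equivalent ring CH positions then gives a single aldehyde. It comes back to the route at 3.

**Further compounds**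

F1 | step 7 | 6-{2-[2-methoxy-3-(3-methylbut-2-en-1-yl)-4-(prop-2-en-1-yloxy)phenyl]-2-oxoethoxy}-3-(3-methylbut-2-en-1-yl)-2,4-bis(prop-2-en-1-yloxy)benzaldehyde | O=Cc1c(OCC=C)c(CC=C(C)C)c(OCC=C)cc1OCC(=O)c1ccc(OCC=C)c(CC=C(C)C)c1OC
F2 | step 7 | (3R)-3-hydroxy-3-[2-methoxy-3-(3-methylbut-2-en-1-yl)-4-(prop-2-en-1-yloxy)phenyl]-6-(3-methylbut-2-en-1-yl)-5,7-bis(prop-2-en-1-yloxy)-2,3-dihydro-4H-chromen-4-one | COc1c([C@@]2(O)COc3cc(OCC=C)c(CC=C(C)C)c(OCC=C)c3C2=O)ccc(OCC=C)c1CC=C(C)C
F3 | step 6 | 2-hydroxy-1-[2-methoxy-3-(3-methylbut-2-en-1-yl)-4-(prop-2-en-1-yloxy)phenyl]ethan-1-one | OCC(=O)c1ccc(OCC=C)c(CC=C(C)C)c1OC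
F4 | step 1 | 2-(3-methylbut-2-en-1-yl)benzene-1,3,5-triol | CC(C)=CCc1c(O)cc(O)cc1O
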